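**Plan**

1. Retrosynthesis first removes the two protecting groups (allyl on the ring B carboxyl, methoxymethyl on the ring A C5 oxygen) and then cuts ring B itself at C5'–C6', the bond between a ring CH and the hydroxyl-bearing carbon.
2. This is possible because ring B is a salicylate: C1' (carboxyl-bearing) and C6' (OH) map onto a malonate carbon and one of its ester carbonyls, C2' (ether oxygen) onto the alkylidene carbon, and C3'H–C4'(CH3)–C5'H onto a 3-methylbut-2-enylidene chain whose terminal methyl becomes C5'.
3. The open-chain precursor is cut at the vinylic C2'–O bond (ring A phenoxide plus a 1-chloroalkylidene malonate) and at the C1'–C2' malonate–acyl bond (diallyl malonate plus 3-methylbut-2-enoyl chloride).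
4. The ring A phenol is cut at C1–CO2Me (ortho-formylation of the phenol, then oxidation) and at C4–Cl (lithiation between OMe and OMOM), back to 4-(benzyloxy)-3-methoxyphenol.
5. Forward: ring A is bought and substituted (steps 1–6), the five-carbon chain is built on the malonate (steps 7–8), the halves are joined through oxygen (step 9), ring B is closed and aromatised (step 10), and acid and phenol are unmasked (steps 11–12).
6. Stereochemistry: the target has no stereocentre and no stereogenic double bond; the two identical malonate esters make the alkylidene geometry irrelevant.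

Key step: step 10

Assumption: 4-(benzyloxy)-3-methoxyphenol is taken as a purchasable starting material; ring A is numbered from the ester-bearing carbon (C1) through the ether carbon (C2), ring B from the carboxyl-bearing carbon (C1') through the ether carbon (C2').

**Route**

Step 1
Reactants: 1 4-(benzyloxy)-3-methoxyphenol
Product: 2 1-(benzyloxy)-2-methoxy-4-(methoxymethoxy)benzene
Conditions: MOMCl, i-Pr2NEt, CH2Cl2, 0 °C → rt
Reagents that add atoms: chloromethyl methyl ether, COCCl
Why: Base-mediated O-alkylation of the phenol with the α-chloro ether (acetal-forming Williamson etherification) should put on the future ring A C5 oxygen a group that strongly directs lithiation and is removable with dilute acid at the end.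

Step 2
Reactants: 2 1-(benzyloxy)-2-methoxy-4-(methoxymethoxy)benzene
Product: 4 1-(benzyloxy)-3-chloro-2-methoxy-4-(methoxymethoxy)benzene, via aryllithium 3 (not isolated)
Conditions: n-BuLi, THF, 0 °C; then C2Cl6, −78 °C → rt
Reagents that add atoms: hexachloroethane, ClC(Cl)(Cl)C(Cl)(Cl)Cl
Why: Directed ortho-metalation: n-BuLi, held by the OMOM and OMe oxygens, should remove only the hydrogen between them (the doubly activated site, as in 1,2,4-trialkoxybenzenes), and chlorine transfer from hexachloroethane to aryllithium 3 fixes the halogen at the future ring A C4, which electrophilic chlorination of a benzoate could not reliably distinguish from C6.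

Step 3
Reactants: 4 1-(benzyloxy)-3-chloro-2-methoxy-4-(methoxymethoxy)benzene
Product: 5 3-chloro-2-methoxy-4-(methoxymethoxy)phenol
Conditions: H2 (1 atm), palladium on carbon (Pd/C, 10 wt% Pd), EtOAc, rt
Reagents that add atoms: none
Why: Catalytic hydrogenolysis of the benzylic C–O bond should be much faster than hydrodechlorination of an electron-rich chloroarene in neutral EtOAc and leaves the MOM acetal untouched, freeing the phenol that directs the next step.

Step 4
Reactants: 5 3-chloro-2-methoxy-4-(methoxymethoxy)phenol
Product: 6 4-chloro-2-hydroxy-3-methoxy-5-(methoxymethoxy)benzaldehyde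
Conditions: MgCl2, Et3N, (CH2O)n, MeCN, reflux; dilute aq. HCl work-up
Reagents that add atoms: paraformaldehyde (as formaldehyde), C=O
Why: Magnesium-mediated ortho-formylation of phenols (Casnati–Skattebøl reaction): the magnesium phenoxide delivers formaldehyde to its only free ortho position and a second formaldehyde oxidises the benzylic alkoxide by hydride transfer, so the carbon of the ring A ester should enter only next to the hydroxyl.

Step 5
Reactants: 6 4-chloro-2-hydroxy-3-methoxy-5-(methoxymethoxy)benzaldehyde
Product: 7 4-chloro-2-hydroxy-3-methoxy-5-(methoxymethoxy)benzoic acid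
Conditions: NaClO2, NaH2PO4, 2-methylbut-2-ene, t-BuOH/H2O, rt
Reagents that add atoms: sodium chlorite, [Na+].[O-]Cl=O
Why: Pinnick oxidation: chlorous acid converts the aldehyde into the acid at about pH 4, where the MOM ether is stable, while excess 2-methylbut-2-ene scavenges hypochlorous acid before it can chlorinate the electron-rich ring.

Step 6
Reactants: 7 4-chloro-2-hydroxy-3-methoxy-5-(methoxymethoxy)benzoic acid
Product: 8 methyl 4-chloro-2-hydroxy-3-methoxy-5-(methoxymethoxy)benzoate
Conditions: MeI, KHCO3, DMF, rt
Reagents that add atoms: iodomethane, CI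
Why: SN2 O-methylation of the carboxylate: KHCO3 ionises only the carboxylic acid, so the chelated and far less acidic ortho-phenol should stay free for the ether-forming step.

Step 7
Reactants: 9 diprop-2-enyl propanedioate (diallyl malonate); 10 3-methylbut-2-enoyl chloride
Product: 12 diprop-2-enyl 2-(3-methylbut-2-enoyl)propanedioate (largely enolised), via chloromagnesium malonate enolate 11 (not isolated)
Conditions: MgCl2, Et3N, MeCN, 0 °C; then 10, 0 °C → rt; dilute aq. HCl work-up
Reagents that add atoms: none
Why: Magnesium chloride/amine soft-enolisation C-acylation of a malonate: the chelated enolate 11 should acylate on carbon and the tricarbonyl product is shielded from a second acylation as its magnesium chelate; any acyl group that enters as the deconjugated 3-methylbut-3-enoyl isomer (via a vinylketene) leads to the same pentadienyl anion in step 10.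

Step 8
Reactants: 12 diprop-2-enyl 2-(3-methylbut-2-enoyl)propanedioate
Product: 13 diprop-2-enyl 2-(1-chloro-3-methylbut-2-en-1-ylidene)propanedioate
Conditions: POCl3, n-Bu3N, toluene, 80 °C
Reagents that add atoms: phosphoryl chloride, O=P(Cl)(Cl)Cl
Why: Deoxychlorination of an enolised acylmalonate (enol dichlorophosphate, then addition–elimination by chloride) is the standard entry to 1-chloroalkylidene malonates and should turn the enol hydroxyl into a vinylic leaving group without touching the allyl esters.

Step 9
Reactants: 8 methyl 4-chloro-2-hydroxy-3-methoxy-5-(methoxymethoxy)benzoate; 13 diprop-2-enyl 2-(1-chloro-3-methylbut-2-en-1-ylidene)propanedioate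
Product: 14 diprop-2-enyl 2-{1-[3-chloro-2-methoxy-6-(methoxycarbonyl)-4-(methoxymethoxy)phenoxy]-3-methylbut-2-en-1-ylidene}propanedioate
Conditions: Cs2CO3, DMF, 0 °C → rt
Reagents that add atoms: none
Why: Nucleophilic vinylic substitution by addition–elimination: the phenoxide of 8 should add to the alkylidene carbon, which is activated by two geminal esters, and chloride is then expelled, so the hindered ring A–O–C2' bond forms at an sp2 carbon without a metal-mediated coupling of two ortho-disubstituted arenes.

Step 10
Reactants: 14 diprop-2-enyl 2-{1-[3-chloro-2-methoxy-6-(methoxycarbonyl)-4-(methoxymethoxy)phenoxy]-3-methylbut-2-en-1-ylidene}propanedioate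
Product: 16 prop-2-enyl 2-[3-chloro-2-methoxy-6-(methoxycarbonyl)-4-(methoxymethoxy)phenoxy]-6-hydroxy-4-methylbenzoate, via cyclohexa-1,3-dienone tautomer 15 (not isolated)
Conditions: KN(SiMe3)2 (1.2 equiv), THF, −78 → 0 °C; then dilute aq. HCl
Reagents that add atoms: none
Why: KN(SiMe3)2 should remove a proton from one of the two terminal methyl groups to give a pentadienyl anion delocalised into the malonate (an ester trienolate); from the s-cis rotamer its CH2 terminus adds to the malonate ester carbonyl on the same side, forming the C5'–C6' bond, the tetrahedral intermediate expels prop-2-en-1-olate, and cyclohexadienone 15 enolises at once to salicylate 16. The closest known reaction is the base-induced Claisen-type benzannulation of 2-alkenylidene malonates to salicylates, used here on a member whose alkylidene carbon carries an aryloxy group. Ring B closes in a 6-(enolendo)-exo-trig mode, which can equally be read as a disrotatory 6π electrocyclisation of the trienolate. No stereocentre is formed. The step needs chemoselectivity for a malonate ester over the ring A methyl ester: the CH2 terminus could reach that ester only through an eight-membered transition state, and addition of the malonate carbon to it would give a non-enolisable β-keto diester that reverts by retro-Claisen cleavage, whereas the wanted closure is made irreversible by aromatisation and phenoxide formation. Because the malonate bears two identical allyl esters and the chain end two identical methyl groups, every rotamer offers the required cis pairing, and only a slight excess of base is used so that the liberated alkoxide is consumed in deprotonating 15 instead of exchanging with the ring A ester.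

Step 11
Reactants: 16 prop-2-enyl 2-[3-chloro-2-methoxy-6-(methoxycarbonyl)-4-(methoxymethoxy)phenoxy]-6-hydroxy-4-methylbenzoate
Product: 17 2-[3-chloro-2-methoxy-6-(methoxycarbonyl)-4-(methoxymethoxy)phenoxy]-6-hydroxy-4-methylbenzoic acid
Conditions: Pd(PPh3)4 (5 mol%), morpholine, THF, rt; then dilute aq. HCl
Reagents that add atoms: none
Why: Tsuji–Trost deallylation: zerovalent palladium ionises the allyl ester to a π-allyl complex that morpholine intercepts, which should release the ring B carboxylic acid while the ring A methyl ester, the aryl chloride and the MOM ether are untouched.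

Step 12
Reactants: 17 2-[3-chloro-2-methoxy-6-(methoxycarbonyl)-4-(methoxymethoxy)phenoxy]-6-hydroxy-4-methylbenzoic acid
Product: 18 2-[3-chloro-4-hydroxy-2-methoxy-6-(methoxycarbonyl)phenoxy]-6-hydroxy-4-methylbenzoic acid
Conditions: 3 M aq. HCl, MeOH, 40 °C
Reagents that add atoms: none
Why: Acid-catalysed acetal exchange with methanol should remove the MOM group as dimethoxymethane; methanol as solvent leaves the ring A methyl ester unchanged, and the 2,6-disubstituted benzoic acid is too hindered to esterify or to lose CO2 at this temperature.

**Compound list**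

1 | 4-(benzyloxy)-3-methoxyphenol | COc1cc(O)ccc1OCc1ccccc1 | starting material
2 | 1-(benzyloxy)-2-methoxy-4-(methoxymethoxy)benzene | COCOc1ccc(OCc2ccccc2)c(OC)c1 | intermediate
3 | [3-(benzyloxy)-2-methoxy-6-(methoxymethoxy)phenyl]lithium | COCOc1ccc(OCc2ccccc2)c(OC)c1[Li] | intermediate
4 | 1-(benzyloxy)-3-chloro-2-methoxy-4-(methoxymethoxy)benzene | COCOc1ccc(OCc2ccccc2)c(OC)c1Cl | intermediate
5 | 3-chloro-2-methoxy-4-(methoxymethoxy)phenol | COCOc1ccc(O)c(OC)c1Cl | intermediate
6 | 4-chloro-2-hydroxy-3-methoxy-5-(methoxymethoxy)benzaldehyde | COCOc1cc(C=O)c(O)c(OC)c1Cl | intermediate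
7 | 4-chloro-2-hydroxy-3-methoxy-5-(methoxymethoxy)benzoic acid | COCOc1cc(C(=O)O)c(O)c(OC)c1Cl | intermediate
8 | methyl 4-chloro-2-hydroxy-3-methoxy-5-(methoxymethoxy)benzoate | COC(=O)c1cc(OCOC)c(Cl)c(OC)c1O | intermediate
9 | diprop-2-enyl propanedioate (diallyl malonate) | C=CCOC(=O)CC(=O)OCC=C | starting material
10 | 3-methylbut-2-enoyl chloride | CC(C)=CC(=O)Cl | starting material
11 | chloromagnesium enolate of diprop-2-enyl propanedioate | C=CCOC(=O)C=C(OCC=C)O[Mg]Cl | intermediate
12 | diprop-2-enyl 2-(3-methylbut-2-enoyl)propanedioate | C=CCOC(=O)C(C(=O)OCC=C)C(=O)C=C(C)C | intermediate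
13 | diprop-2-enyl 2-(1-chloro-3-methylbut-2-en-1-ylidene)propanedioate | C=CCOC(=O)C(C(=O)OCC=C)=C(Cl)C=C(C)C | intermediate
14 | diprop-2-enyl 2-{1-[3-chloro-2-methoxy-6-(methoxycarbonyl)-4-(methoxymethoxy)phenoxy]-3-methylbut-2-en-1-ylidene}propanedioate | COC(=O)c1cc(OCOC)c(Cl)c(OC)c1OC(C=C(C)C)=C(C(=O)OCC=C)C(=O)OCC=C | intermediate
15 | prop-2-enyl 2-[3-chloro-2-methoxy-6-(methoxycarbonyl)-4-(methoxymethoxy)phenoxy]-4-methyl-6-oxocyclohexa-1,3-diene-1-carboxylate | COC(=O)c1cc(OCOC)c(Cl)c(OC)c1OC1=C(C(=O)OCC=C)C(=O)CC(C)=C1 | intermediate
16 | prop-2-enyl 2-[3-chloro-2-methoxy-6-(methoxycarbonyl)-4-(methoxymethoxy)phenoxy]-6-hydroxy-4-methylbenzoate | COC(=O)c1cc(OCOC)c(Cl)c(OC)c1Oc1cc(C)cc(O)c1C(=O)OCC=C | intermediate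
17 | 2-[3-chloro-2-methoxy-6-(methoxycarbonyl)-4-(methoxymethoxy)phenoxy]-6-hydroxy-4-methylbenzoic acid | COC(=O)c1cc(OCOC)c(Cl)c(OC)c1Oc1cc(C)cc(O)c1C(=O)O | intermediate
18 | 2-[3-chloro-4-hydroxy-2-methoxy-6-(methoxycarbonyl)phenoxy]-6-hydroxy-4-methylbenzoic acid | COC(=O)c1cc(O)c(Cl)c(OC)c1Oc1cc(C)cc(O)c1C(=O)O | target

**Step count and risks**

Total steps: 12. Longest linear sequence: 10 steps (steps 1–6 and 9–12, from 1); the malonate branch (steps 7–8) joins at step 9.

Steps most likely to fail:

1. Step 10. The trienolate may fail to close: its charge rests largely on the malonate end, so ring closure can be slow. On warming the anion may instead shed aryloxide, exchange esters with the liberated alkoxide, or oligomerise. Fallback, setting out from 8 and returning at 17: the diaryl ether is made by nucleophilic aromatic substitution on a purchased ring B arene. Commercial 2,6-difluoro-4-methylbenzaldehyde is treated with one equivalent of sodium prop-2-en-1-olate (allyl alcohol, NaH, THF, 0 °C) to give 2-fluoro-4-methyl-6-(prop-2-enyloxy)benzaldehyde F1. Phenol 8 then displaces the second, aldehyde-activated fluoride (K2CO3, N,N-dimethylacetamide, 100 °C) to give methyl 4-chloro-2-[2-formyl-5-methyl-3-(prop-2-enyloxy)phenoxy]-3-methoxy-5-(methoxymethoxy)benzoate F2. Pinnick oxidation as in step 5 gives 2-[3-chloro-2-methoxy-6-(methoxycarbonyl)-4-(methoxymethoxy)phenoxy]-4-methyl-6-(prop-2-enyloxy)benzoic acid F3. Pd(PPh3)4 with morpholine then cleaves the aryl allyl ether to give 17, from which step 12 completes the synthesis.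

2. Step 8. Hot POCl3 may isomerise or polymerise the dienyl tricarbonyl or attack the allyl esters, and the chloride may hydrolyse back on work-up. Fallback, setting out from 12 and returning at 14: the enol is activated as a sulfonate instead of a halide. Treatment of 12 with TsCl, N-methylimidazole and Et3N in MeCN at 0 °C should give diprop-2-enyl 2-{3-methyl-1-[(4-methylphenyl)sulfonyloxy]but-2-en-1-ylidene}propanedioate F4. This undergoes the same addition–elimination with phenol 8 (Cs2CO3, DMF) to give 14.

3. Step 3. Hydrogenolysis may over-reduce, removing the aryl chloride along with the benzyl group. Fallback, setting out from 2 and returning at 5: debenzylation and chlorination are reversed so that hydrogen never meets the C–Cl bond. Compound 2 is hydrogenolysed (H2, Pd/C, EtOAc) to 2-methoxy-4-(methoxymethoxy)phenol F5. With 2.2 equivalents of n-BuLi in THF at 0 °C this should give lithium 3-lithio-2-methoxy-4-(methoxymethoxy)phenolate F6, metalated again between OMe and OMOM. Hexachloroethane then delivers 5 directly, which also avoids any benzylic lithiation in step 2.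

Further compounds
F1 | step 10 | 2-fluoro-4-methyl-6-(prop-2-enyloxy)benzaldehyde | C=CCOc1cc(C)cc(F)c1C=O
F2 | step 10 | methyl 4-chloro-2-[2-formyl-5-methyl-3-(prop-2-enyloxy)phenoxy]-3-methoxy-5-(methoxymethoxy)benzoate | COC(=O)c1cc(OCOC)c(Cl)c(OC)c1Oc1cc(C)cc(OCC=C)c1C=O
F3 | step 10 | 2-[3-chloro-2-methoxy-6-(methoxycarbonyl)-4-(methoxymethoxy)phenoxy]-4-methyl-6-(prop-2-enyloxy)benzoic acid | COC(=O)c1cc(OCOC)c(Cl)c(OC)c1Oc1cc(C)cc(OCC=C)c1C(=O)O
F4 | step 8 | diprop-2-enyl 2-{3-methyl-1-[(4-methylphenyl)sulfonyloxy]but-2-en-1-ylidene}propanedioate | C=CCOC(=O)C(C(=O)OCC=C)=C(OS(=O)(=O)c1ccc(C)cc1)C=C(C)C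
F5 | step 3 | 2-methoxy-4-(methoxymethoxy)phenol | COCOc1ccc(O)c(OC)c1
F6 | step 3 | lithium 3-lithio-2-methoxy-4-(methoxymethoxy)phenolate | COCOc1ccc(O[Li])c(OC)c1[Li]
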